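**Retrosynthetic overview**

1. Bisoflavolin J (14) ⇐ its unit-B 7,4'-di-O-methyl ether 13, by two aryl methyl ether cleavages at the end.
2. 13 ⇐ arylacetic acid 10 + 2-chlororesorcinol 11 + DMF: the pyranone of unit A is cut at C4–C4a (acylation), C2–C3 and C2–O1 (C2 from DMF). The strategy rests on the carbocycle of unit A (C4a–C5–C6–C7–C8–C8a, with O1 on C8a, Cl on C8, OH on C7): it is 2-chlororesorcinol, whose mirror plane through C2(Cl) and C5 makes its two acylation sites identical.
3. 10 ⇐ isoflavone ester 9 ⇐ 2-hydroxydeoxybenzoin 7 (pyranone of unit B closed with DMF as C2) ⇐ Friedel–Crafts ketone 6 ⇐ diaryl ether 3 + 4-methoxyphenylacetic acid 4.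
4. 3 ⇐ 2,6-dimethoxyphenol 1 + methyl 4-bromophenylacetate 2 by copper-catalysed C–O coupling.
5. Ring order: diaryl ether first, then the pyranone of unit B (step 4), then the pyranone of unit A (step 6).

Key step: step 6

Remark: the target has no stereocentre and no hindered axis, so it is a single achiral compound and the route needs no stereocontrol.

**Route**

Step 1
Reactants: 1 2,6-dimethoxyphenol; 2 methyl 2-(4-bromophenyl)acetate
Product: 3 methyl 2-[4-(2,6-dimethoxyphenoxy)phenyl]acetate
Conditions: CuI (10 mol%), picolinic acid (20 mol%), K3PO4 (2 equiv), DMSO, 90 °C, Ar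
Reagents that add atoms: none
Why: Ullmann-type Cu(I)/picolinate C–O coupling accepts di-ortho-substituted phenols and aryl bromides, and anhydrous phosphate under argon should leave the methyl ester and its benzylic CH2 untouched.

Step 2
Reactants: 3 methyl 2-[4-(2,6-dimethoxyphenoxy)phenyl]acetate; 4 2-(4-methoxyphenyl)acetic acid
Product: 6 methyl 2-[4-[2,6-dimethoxy-3-[2-(4-methoxyphenyl)acetyl]phenoxy]phenyl]acetate, via 2-(4-methoxyphenyl)acetyl chloride 5 (not isolated)
Conditions: 4, (COCl)2, cat. DMF, CH2Cl2, rt, evaporate; then 3, AlCl3 (2.5 equiv), CH2Cl2, −10 → 0 °C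
Reagents that add atoms: none
Why: Friedel–Crafts acylation should go to C3 of the 2,6-dimethoxyphenoxy ring (ortho to one OMe and para to the other, the counterpart of C4 of 1,2,3-trimethoxybenzene), which is far more nucleophilic than C4 of that ring or the mono-oxygenated phenylacetate ring, while the low temperature limits premature ether cleavage.

Step 3
Reactants: 6 methyl 2-[4-[2,6-dimethoxy-3-[2-(4-methoxyphenyl)acetyl]phenoxy]phenyl]acetate
Product: 7 methyl 2-[4-[2-hydroxy-6-methoxy-3-[2-(4-methoxyphenyl)acetyl]phenoxy]phenyl]acetate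
Conditions: BCl3 (1 M in CH2Cl2, 2.5 equiv), CH2Cl2, −78 → 0 °C; H2O
Reagents that add atoms: none
Why: In this chelation-controlled demethylation BCl3 binds the ketone and cleaves only the methoxy ortho to it, so the para methoxy, the anisyl ether, the diaryl ether and the methyl ester should survive at or below 0 °C.

Step 4
Reactants: 7 methyl 2-[4-[2-hydroxy-6-methoxy-3-[2-(4-methoxyphenyl)acetyl]phenoxy]phenyl]acetate
Product: 9 methyl 2-[4-[[7-methoxy-3-(4-methoxyphenyl)-4-oxochromen-8-yl]oxy]phenyl]acetate, via difluoroboron-chelated hydroxyketone 8 (not isolated)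
Conditions: BF3·OEt2, DMF, rt; then MsCl, 70 °C; H2O
Reagents that add atoms: N,N-dimethylformamide, CN(C)C=O
Why: This is the standard one-carbon closure of a 2-hydroxydeoxybenzoin to an isoflavone, in which the BF2 chelate activates the methylene toward the chloroiminium ion from DMF/MsCl and O-attack followed by loss of dimethylamine closes the pyranone of unit B, the ester being inert to these acidic conditions.

Step 5
Reactants: 9 methyl 2-[4-[[7-methoxy-3-(4-methoxyphenyl)-4-oxochromen-8-yl]oxy]phenyl]acetate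
Product: 10 2-[4-[[7-methoxy-3-(4-methoxyphenyl)-4-oxochromen-8-yl]oxy]phenyl]acetic acid
Conditions: 6 M HCl, 1,4-dioxane, 90 °C
Reagents that add atoms: water, O
Why: Acid-catalysed ester hydrolysis is chosen over saponification because the 4-pyranone ring of an isoflavone opens with hydroxide but is stable to aqueous acid, as are the aryl methyl ethers and the diaryl ether.

Step 6
Reactants: 10 2-[4-[[7-methoxy-3-(4-methoxyphenyl)-4-oxochromen-8-yl]oxy]phenyl]acetic acid; 11 2-chlororesorcinol (1.3 equiv)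
Product: 13 8-chloro-7-hydroxy-3-[4-[[7-methoxy-3-(4-methoxyphenyl)-4-oxochromen-8-yl]oxy]phenyl]chromen-4-one, via difluoroboron-chelated deoxybenzoin 12 (not isolated)
Conditions: BF3·OEt2 (neat), 85 °C; then DMF, MsCl, 70 °C; aq. NaOAc
Reagents that add atoms: N,N-dimethylformamide, CN(C)C=O
Why: BF3 turns the arylacetic acid into an acyl-transfer species that C-acylates 2-chlororesorcinol at C4 (ortho to one OH, para to the other; Nencki/Friedel–Crafts type, possibly through the aryl ester and a Fries shift), and the resulting o-hydroxyketone is held as its BF2 chelate 12, which acidifies the benzylic CH2. The chloroiminium ion made from DMF and MsCl then attacks that methylene (C3–C2 bond), the chelated phenolic oxygen adds to the new iminium carbon (O1–C2 bond, 6-exo-trig) and loss of dimethylamine gives the aromatic 4-pyranone of unit A. The closest known reaction type is the one-pot BF3·OEt2 acylation of resorcinols with arylacetic acids followed by DMF/MsCl closure to 7-hydroxyisoflavones. Regiochemistry needs no control, because C4 and C6 of 2-chlororesorcinol are mirror images and only the hydroxyl ortho to the ketone, the one next to chlorine, can reach C2, so chlorine lands on C8 and the 7-OH stays free without protection. Chemoselectivity is needed between the free resorcinol and the three ether-bearing rings of 10; it is secured by the two free hydroxyls of 11 (much stronger activation, and an O-acylation/Fries pathway open only to a phenol) while the chromone of 10 is deactivated by BF3 coordination. No stereocentre is formed.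

Step 7
Reactants: 13 8-chloro-7-hydroxy-3-[4-[[7-methoxy-3-(4-methoxyphenyl)-4-oxochromen-8-yl]oxy]phenyl]chromen-4-one
Product: 14 bisoflavolin J, 8-chloro-7-hydroxy-3-[4-[[7-hydroxy-3-(4-hydroxyphenyl)-4-oxochromen-8-yl]oxy]phenyl]chromen-4-one
Conditions: BBr3 (8 equiv), CH2Cl2, −78 °C → rt; H2O
Reagents that add atoms: none
Why: BBr3 cleavage of aryl methyl ethers (Lewis adduct, then bromide attack on the methyl carbon) should remove both O-methyl groups, while the diaryl ether (no sp3 carbon on oxygen), the aryl chloride and both chromone rings are inert, the excess reagent covering coordination to the two carbonyls and the free phenol.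

**Compound list**

1 | 2,6-dimethoxyphenol | COc1cccc(OC)c1O | starting material
2 | methyl 2-(4-bromophenyl)acetate | COC(=O)Cc1ccc(Br)cc1 | starting material
3 | methyl 2-[4-(2,6-dimethoxyphenoxy)phenyl]acetate | COC(=O)Cc1ccc(Oc2c(OC)cccc2OC)cc1 | intermediate
4 | 2-(4-methoxyphenyl)acetic acid | COc1ccc(CC(=O)O)cc1 | starting material
5 | 2-(4-methoxyphenyl)acetyl chloride | COc1ccc(CC(=O)Cl)cc1 | intermediate
6 | methyl 2-[4-[2,6-dimethoxy-3-[2-(4-methoxyphenyl)acetyl]phenoxy]phenyl]acetate | COC(=O)Cc1ccc(Oc2c(OC)ccc(C(=O)Cc3ccc(OC)cc3)c2OC)cc1 | intermediate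
7 | methyl 2-[4-[2-hydroxy-6-methoxy-3-[2-(4-methoxyphenyl)acetyl]phenoxy]phenyl]acetate | COC(=O)Cc1ccc(Oc2c(OC)ccc(C(=O)Cc3ccc(OC)cc3)c2O)cc1 | intermediate
8 | difluoroboron chelate of hydroxyketone 7 (2,2-difluoro-1,3,2-dioxaborinine fused to the phenoxy ring) | COC(=O)Cc1ccc(Oc2c(OC)ccc3c2O[B-](F)(F)[O+]=C3Cc2ccc(OC)cc2)cc1 | intermediate
9 | methyl 2-[4-[[7-methoxy-3-(4-methoxyphenyl)-4-oxochromen-8-yl]oxy]phenyl]acetate | COC(=O)Cc1ccc(Oc2c(OC)ccc3c(=O)c(-c4ccc(OC)cc4)coc23)cc1 | intermediate
10 | 2-[4-[[7-methoxy-3-(4-methoxyphenyl)-4-oxochromen-8-yl]oxy]phenyl]acetic acid | O=C(O)Cc1ccc(Oc2c(OC)ccc3c(=O)c(-c4ccc(OC)cc4)coc23)cc1 | intermediate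
11 | 2-chlororesorcinol (2-chlorobenzene-1,3-diol) | Oc1cccc(O)c1Cl | starting material
12 | difluoroboron chelate of 1-(3-chloro-2,4-dihydroxyphenyl)-2-[4-[[7-methoxy-3-(4-methoxyphenyl)-4-oxochromen-8-yl]oxy]phenyl]ethanone | COc1ccc(-c2coc3c(Oc4ccc(CC5=[O+][B-](F)(F)Oc6c(Cl)c(O)ccc65)cc4)c(OC)ccc3c2=O)cc1 | intermediate
13 | 8-chloro-7-hydroxy-3-[4-[[7-methoxy-3-(4-methoxyphenyl)-4-oxochromen-8-yl]oxy]phenyl]chromen-4-one | O=c1c(-c2ccc(Oc3c(OC)ccc4c(=O)c(-c5ccc(OC)cc5)coc34)cc2)coc2c(Cl)c(O)ccc12 | intermediate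
14 | bisoflavolin J, 8-chloro-7-hydroxy-3-[4-[[7-hydroxy-3-(4-hydroxyphenyl)-4-oxochromen-8-yl]oxy]phenyl]chromen-4-one | O=c1c(-c2ccc(Oc3c(O)ccc4c(=O)c(-c5ccc(O)cc5)coc34)cc2)coc2c(Cl)c(O)ccc12 | target

**Step count**

Total: 7 steps. Longest linear sequence: 7 steps (1 → 3 → 6 → 7 → 9 → 10 → 13 → 14).

**Steps most likely to fail**

Step 6. The C-acylation may stall, because chlorine lowers the nucleophilicity of the resorcinol and the acid is bulky and BF3-coordinated. O-acylation without Fries shift, or slow ether cleavage and self-acylation of the acid partner at 85 °C, could then take over.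
Fallback: this sets out from acid 10 and returns to the route at target 14. Oxalyl chloride with catalytic DMF should give 2-[4-[[7-methoxy-3-(4-methoxyphenyl)-4-oxochromen-8-yl]oxy]phenyl]acetyl chloride F1. AlCl3-mediated Friedel–Crafts acylation of commercial 2-chloro-1,3-dimethoxybenzene, whose C4 is ortho to one methoxy and para to the other, should give 1-(3-chloro-2,4-dimethoxyphenyl)-2-[4-[[7-methoxy-3-(4-methoxyphenyl)-4-oxochromen-8-yl]oxy]phenyl]ethanone F2. BCl3 should then cleave only the methoxy ortho to the ketone, giving 1-(3-chloro-2-hydroxy-4-methoxyphenyl)-2-[4-[[7-methoxy-3-(4-methoxyphenyl)-4-oxochromen-8-yl]oxy]phenyl]ethanone F3. Closure with DMF dimethyl acetal (toluene, 90 °C) should give 8-chloro-7-methoxy-3-[4-[[7-methoxy-3-(4-methoxyphenyl)-4-oxochromen-8-yl]oxy]phenyl]chromen-4-one F4. BBr3 would then cleave all three methyl ethers to 14.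

Step 1. Ligand exchange at copper may be slow with the di-ortho-methoxy phenoxide, so that hydrodebromination, ester hydrolysis or enolate side reactions of the arylacetate win under the basic conditions.
Fallback: this sets out from phenol 1 and returns at diaryl ether 3. SNAr of 1 on 4-fluoroacetophenone (K2CO3, DMF, 130 °C) should give 1-[4-(2,6-dimethoxyphenoxy)phenyl]ethanone F5. A Willgerodt–Kindler reaction (S8, morpholine, 130 °C) would move the carbonyl to the chain end as 2-[4-(2,6-dimethoxyphenoxy)phenyl]-1-(morpholin-4-yl)ethanethione F6. Hydrolysis (KOH, aqueous EtOH, reflux) should give 2-[4-(2,6-dimethoxyphenoxy)phenyl]acetic acid F7, and Fischer esterification (MeOH, H2SO4) gives 3.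

Step 2. Acylation may occur at C4 of the trioxygenated ring or on the phenylacetate ring, and AlCl3 may cause uncontrolled ether cleavage or self-condensation of the acid chloride.
Fallback: this sets out from acid 4 and returns at isoflavone ester 9, with the regiochemistry fixed by pyrogallol and the diaryl ether made late. BF3·OEt2 acylation of pyrogallol by 4 (only C4 is open ortho/para to the hydroxyls) should give 2-(4-methoxyphenyl)-1-(2,3,4-trihydroxyphenyl)ethanone F8. DMF/MsCl closure should give 7,8-dihydroxy-3-(4-methoxyphenyl)chromen-4-one F9. One equivalent of MeI with K2CO3 in DMF should methylate the more acidic 7-OH (conjugated to C4=O), giving 8-hydroxy-7-methoxy-3-(4-methoxyphenyl)chromen-4-one F10. Copper-catalysed O-arylation of F10 with bromide 2 under the conditions of step 1 would give 9.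

**Further compounds**

F1 | step 6 | 2-[4-[[7-methoxy-3-(4-methoxyphenyl)-4-oxochromen-8-yl]oxy]phenyl]acetyl chloride | O=C(Cl)Cc1ccc(Oc2c(OC)ccc3c(=O)c(-c4ccc(OC)cc4)coc23)cc1
F2 | step 6 | 1-(3-chloro-2,4-dimethoxyphenyl)-2-[4-[[7-methoxy-3-(4-methoxyphenyl)-4-oxochromen-8-yl]oxy]phenyl]ethanone | COc1ccc(C(=O)Cc2ccc(Oc3c(OC)ccc4c(=O)c(-c5ccc(OC)cc5)coc34)cc2)c(OC)c1Cl
F3 | step 6 | 1-(3-chloro-2-hydroxy-4-methoxyphenyl)-2-[4-[[7-methoxy-3-(4-methoxyphenyl)-4-oxochromen-8-yl]oxy]phenyl]ethanone | COc1ccc(C(=O)Cc2ccc(Oc3c(OC)ccc4c(=O)c(-c5ccc(OC)cc5)coc34)cc2)c(O)c1Cl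
F4 | step 6 | 8-chloro-7-methoxy-3-[4-[[7-methoxy-3-(4-methoxyphenyl)-4-oxochromen-8-yl]oxy]phenyl]chromen-4-one | O=c1c(-c2ccc(Oc3c(OC)ccc4c(=O)c(-c5ccc(OC)cc5)coc34)cc2)coc2c(Cl)c(OC)ccc12
F5 | step 1 | 1-[4-(2,6-dimethoxyphenoxy)phenyl]ethanone | CC(=O)c1ccc(Oc2c(OC)cccc2OC)cc1
F6 | step 1 | 2-[4-(2,6-dimethoxyphenoxy)phenyl]-1-(morpholin-4-yl)ethanethione | COc1cccc(OC)c1Oc1ccc(CC(=S)N2CCOCC2)cc1
F7 | step 1 | 2-[4-(2,6-dimethoxyphenoxy)phenyl]acetic acid | COc1cccc(OC)c1Oc1ccc(CC(=O)O)cc1
F8 | step 2 | 2-(4-methoxyphenyl)-1-(2,3,4-trihydroxyphenyl)ethanone | COc1ccc(CC(=O)c2ccc(O)c(O)c2O)cc1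
F9 | step 2 | 7,8-dihydroxy-3-(4-methoxyphenyl)chromen-4-one | COc1ccc(-c2coc3c(O)c(O)ccc3c2=O)cc1
F10 | step 2 | 8-hydroxy-7-methoxy-3-(4-methoxyphenyl)chromen-4-one | COc1ccc(-c2coc3c(O)c(OC)ccc3c2=O)cc1
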